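**Assumption:** the target SMILES is read as (1R,3R,4S,7R,11E) in cembrane numbering (C1 carries the oxygenated isopropyl carbon C15); this numbering labels atoms throughout.

## Retrosynthetic overview

1. The 14-membered carbocycle is closed last, at C7–C8, by Ni/Cr coupling of an enol triflate with an aldehyde (20 ⇒ 19).
2. The oxane ring is closed before that: the tertiary C4–OH adds to the C1 isopropenyl group to make the C4–O–C15 ether (17 ⇒ 15).
3. Key bond C3–C4: metallated 2,3-dihydrofuran, an acyl anion equivalent carrying C4–C7, is acylated by the C3 Weinreb amide; C3 is then set by CBS reduction and C4 by chelation-controlled MeMgBr addition.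
4. C1 comes from an auxiliary-controlled isopropenyl 1,4-addition to an enoyl imide made by cross-metathesis of the geranylacetone enol triflate with an acryloyl oxazolidinone.
5. Ring order: oxane first, macrocycle second.

## Route

Step 1
Reactants: 1 geranylacetone
Product: 3 (5E)-6,10-dimethylundeca-1,5,9-trien-2-yl trifluoromethanesulfonate, via lithium enolate 2 (not isolated)
Conditions: LiN(i-Pr)2, THF, −78 °C; then PhNTf2, −78 → 0 °C
Reagents that add atoms: N-phenylbis(trifluoromethanesulfonimide), O=S(=O)(N(c1ccccc1)S(=O)(=O)C(F)(F)F)C(F)(F)F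
Why: Kinetic deprotonation of the methyl ketone at CH3 by the hindered amide base and O-triflation of the enolate (enol triflate formation) give the 2-triflyloxy-1-alkene needed for the final Ni/Cr coupling; no stereocentre is formed and both trisubstituted alkenes are untouched.

Step 2
Reactants: 3 (5E)-6,10-dimethylundeca-1,5,9-trien-2-yl trifluoromethanesulfonate; 4 (4S)-3-acryloyl-4-phenyl-1,3-oxazolidin-2-one
Product: 5 (4S)-3-[(2E,6E)-6-methyl-10-(trifluoromethanesulfonyloxy)undeca-2,6,10-trienoyl]-4-phenyl-1,3-oxazolidin-2-one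
Conditions: second-generation Hoveyda–Grubbs catalyst (5 mol%), CH2Cl2, 40 °C
Reagents that add atoms: none
Why: Olefin cross-metathesis exchanges the isopropylidene of the prenyl terminus for the acryloyl alkylidene with loss of volatile isobutene, the internal trisubstituted C11=C12 alkene and the electron-poor enol triflate alkene are too hindered or deactivated to engage, and the conjugated product forms as the E isomer.

Step 3
Reactants: 5 (4S)-3-[(2E,6E)-6-methyl-10-(trifluoromethanesulfonyloxy)undeca-2,6,10-trienoyl]-4-phenyl-1,3-oxazolidin-2-one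
Product: 6 (4S)-3-[(3R,6E)-6-methyl-3-(prop-1-en-2-yl)-10-(trifluoromethanesulfonyloxy)undeca-6,10-dienoyl]-4-phenyl-1,3-oxazolidin-2-one
Conditions: isopropenylmagnesium bromide, CuBr·SMe2 (30 mol%), THF/Me2S, −78 → −40 °C
Reagents that add atoms: isopropenylmagnesium bromide, CC(=C)[Mg]Br
Why: Copper-catalysed conjugate addition of the Grignard reagent to the magnesium-chelated s-cis N-enoyl oxazolidinone, in which the 4-phenyl group blocks one face so that the isopropenyl group enters anti to it and sets C1 as R, while the enol triflate is inert at this temperature.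

Step 4
Reactants: 6 (4S)-3-[(3R,6E)-6-methyl-3-(prop-1-en-2-yl)-10-(trifluoromethanesulfonyloxy)undeca-6,10-dienoyl]-4-phenyl-1,3-oxazolidin-2-one
Product: 7 (3R,6E)-N-methoxy-N,6-dimethyl-3-(prop-1-en-2-yl)-10-(trifluoromethanesulfonyloxy)undeca-6,10-dienamide
Conditions: MeNHOMe·HCl, AlMe3, CH2Cl2, 0 °C → rt
Reagents that add atoms: N,O-dimethylhydroxylamine hydrochloride, CNOC.Cl
Why: Aluminium amide aminolysis of the exocyclic imide carbonyl (Weinreb amide formation) releases the auxiliary and gives a partner that can be acylated only once; C1 cannot epimerise.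

Step 5
Reactants: 7 (3R,6E)-N-methoxy-N,6-dimethyl-3-(prop-1-en-2-yl)-10-(trifluoromethanesulfonyloxy)undeca-6,10-dienamide; 8 2,3-dihydrofuran
Product: 11 (5E,9R)-11-(4,5-dihydrofuran-2-yl)-6-methyl-11-oxo-9-(prop-1-en-2-yl)undeca-1,5-dien-2-yl trifluoromethanesulfonate, via 5-lithio-2,3-dihydrofuran 9 (not isolated), via dihydrofuranylmagnesium bromide 10 (not isolated)
Conditions: 8, t-BuLi, THF, −78 → 0 °C; MgBr2·OEt2, −78 °C; then 7, −78 → 0 °C
Reagents that add atoms: none
Why: Acyl anion equivalent chemistry (α-metallated enol ether acylated by a Weinreb amide): the metallated cyclic enol ether is a masked C4 acyl carbanion that attacks the amide carbonyl carbon C3 once through a chelated tetrahedral intermediate, so two carbons that both end at carbonyl level are joined and C4–C7 arrive in one reagent, transmetallation to magnesium keeps the reagent off the enol triflate, and no stereocentre is formed.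

Step 6
Reactants: 11 (5E,9R)-11-(4,5-dihydrofuran-2-yl)-6-methyl-11-oxo-9-(prop-1-en-2-yl)undeca-1,5-dien-2-yl trifluoromethanesulfonate
Product: 12 (5E,9R,11R)-11-(4,5-dihydrofuran-2-yl)-11-hydroxy-6-methyl-9-(prop-1-en-2-yl)undeca-1,5-dien-2-yl trifluoromethanesulfonate
Conditions: (S)-2-methyl-CBS-oxazaborolidine (20 mol%), catecholborane, toluene, −78 °C
Reagents that add atoms: none
Why: Corey–Bakshi–Shibata reduction in which the oxazaborolidine–borane complex binds the ketone anti to the larger α-alkoxyalkenyl substituent and delivers hydride to one face, setting C3 as R, while catecholborane at −78 °C avoids hydroboration and 1,4-reduction.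

Step 7
Reactants: 12 (5E,9R,11R)-11-(4,5-dihydrofuran-2-yl)-11-hydroxy-6-methyl-9-(prop-1-en-2-yl)undeca-1,5-dien-2-yl trifluoromethanesulfonate
Product: 13 (5E,9R,11R)-11,15-dihydroxy-6-methyl-12-oxo-9-(prop-1-en-2-yl)pentadeca-1,5-dien-2-yl trifluoromethanesulfonate
Conditions: HCl (0.05 M, cat.), THF/H2O, 0 °C
Reagents that add atoms: water, O
Why: Acid-catalysed enol ether hydrolysis (protonation at C5, hydration of the oxocarbenium ion, ring opening) unmasks the C4 ketone and the C7 primary alcohol without touching C3; the product equilibrates with its cyclic hemiketal.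

Step 8
Reactants: 13 (5E,9R,11R)-11,15-dihydroxy-6-methyl-12-oxo-9-(prop-1-en-2-yl)pentadeca-1,5-dien-2-yl trifluoromethanesulfonate
Product: 14 (5E,9R,11R,12S)-11,12,15-trihydroxy-6,12-dimethyl-9-(prop-1-en-2-yl)pentadeca-1,5-dien-2-yl trifluoromethanesulfonate
Conditions: MeMgBr (5 equiv), THF, −78 → −30 °C
Reagents that add atoms: methylmagnesium bromide, C[Mg]Br
Why: Cram-chelate controlled Grignard addition in which magnesium bridges the C3 alkoxide and the C4 carbonyl oxygen and methyl attacks from the side of the small C3 hydrogen, setting the quaternary carbinol C4 as S (the 3R,4S relationship of the target).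

Step 9
Reactants: 14 (5E,9R,11R,12S)-11,12,15-trihydroxy-6,12-dimethyl-9-(prop-1-en-2-yl)pentadeca-1,5-dien-2-yl trifluoromethanesulfonate
Product: 15 (5E,9R,11R,12S)-12-hydroxy-6,12-dimethyl-9-(prop-1-en-2-yl)-2-(trifluoromethanesulfonyloxy)pentadeca-1,5-diene-11,15-diyl diacetate
Conditions: Ac2O (2.5 equiv), pyridine, DMAP (cat.), CH2Cl2, 0 °C
Reagents that add atoms: acetic anhydride, CC(=O)OC(C)=O
Why: DMAP-catalysed acylation esterifies the secondary C3 and primary C7 hydroxyls while the hindered tertiary C4 hydroxyl stays free; the C3 acetate is the one in the target and it prevents five-membered ether formation in the next step.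

Step 10
Reactants: 15 (5E,9R,11R,12S)-12-hydroxy-6,12-dimethyl-9-(prop-1-en-2-yl)-2-(trifluoromethanesulfonyloxy)pentadeca-1,5-diene-11,15-diyl diacetate
Product: 17 (2S,3R,5R)-2-(3-acetoxypropyl)-2,6,6-trimethyl-5-[(3E)-3-methyl-7-(trifluoromethanesulfonyloxy)octa-3,7-dien-1-yl]oxan-3-yl acetate, via organomercurial 16 (not isolated)
Conditions: Hg(O2CCF3)2, CH2Cl2, −20 °C; then NaBH4, aq NaOH, −10 °C
Reagents that add atoms: none
Why: Intramolecular alkoxymercuration–demercuration in which divalent mercury activates the 1,1-disubstituted isopropenyl alkene (faster than the trisubstituted alkene, the enol triflate alkene being deactivated), the only free hydroxyl (C4–OH) attacks the tertiary carbon C15 in a 6-exo Markovnikov closure and borohydride replaces mercury by hydrogen, so the C4–O bond is retained and no new stereocentre results.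

Step 11
Reactants: 17 (2S,3R,5R)-2-(3-acetoxypropyl)-2,6,6-trimethyl-5-[(3E)-3-methyl-7-(trifluoromethanesulfonyloxy)octa-3,7-dien-1-yl]oxan-3-yl acetate
Product: 18 (2S,3R,5R)-2-(3-hydroxypropyl)-2,6,6-trimethyl-5-[(3E)-3-methyl-7-(trifluoromethanesulfonyloxy)octa-3,7-dien-1-yl]oxan-3-yl acetate
Conditions: K2CO3 (0.1 equiv), MeOH, 0 °C
Reagents that add atoms: none
Why: Base-catalysed transesterification (methanolysis) removes the unhindered primary acetate much faster than the secondary acetate flanked by the quaternary C4, and the enol triflate survives the short cold exposure.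

Step 12
Reactants: 18 (2S,3R,5R)-2-(3-hydroxypropyl)-2,6,6-trimethyl-5-[(3E)-3-methyl-7-(trifluoromethanesulfonyloxy)octa-3,7-dien-1-yl]oxan-3-yl acetate
Product: 19 (2S,3R,5R)-2,6,6-trimethyl-2-(3-oxopropyl)-5-[(3E)-3-methyl-7-(trifluoromethanesulfonyloxy)octa-3,7-dien-1-yl]oxan-3-yl acetate
Conditions: Dess–Martin periodinane, NaHCO3, CH2Cl2, rt
Reagents that add atoms: none
Why: Dess–Martin oxidation converts the primary alcohol into the C7 aldehyde under buffered conditions; with C4–O tied up as the ether no lactol can form.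

Step 13
Reactants: 19 (2S,3R,5R)-2,6,6-trimethyl-2-(3-oxopropyl)-5-[(3E)-3-methyl-7-(trifluoromethanesulfonyloxy)octa-3,7-dien-1-yl]oxan-3-yl acetate
Product: 20 (1R,3R,4S,7R,11E)-7-hydroxy-4,15-epoxycembra-8(19),11-dien-3-yl acetate
Conditions: CrCl2 (4 equiv), chiral oxazoline–sulfonamide ligand of the Kishi type (enantiomer giving 7R), Et3N, NiCl2 (5 mol%), THF, rt, 2 mM
Reagents that add atoms: none
Why: Nozaki–Hiyama–Kishi macrocyclisation in which zerovalent nickel inserts into the enol triflate, transmetallation gives an alkenyl species of trivalent chromium that adds to the aldehyde at high dilution to close the 14-membered ring and create the 2-methylene carbinol, and the chromium-bound chiral sulfonamide ligand controls the aldehyde face to set C7 as R.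

## Compound list

1 | geranylacetone, (5E)-6,10-dimethylundeca-5,9-dien-2-one | CC(=O)CC/C=C(\C)CCC=C(C)C | starting material
2 | lithium (5E)-6,10-dimethylundeca-1,5,9-trien-2-olate (not isolated) | C=C(O[Li])CC/C=C(\C)CCC=C(C)C | intermediate
3 | (5E)-6,10-dimethylundeca-1,5,9-trien-2-yl trifluoromethanesulfonate | C=C(OS(=O)(=O)C(F)(F)F)CC/C=C(\C)CCC=C(C)C | intermediate
4 | (4S)-3-acryloyl-4-phenyl-1,3-oxazolidin-2-one | C=CC(=O)N1[C@@H](c2ccccc2)COC1=O | starting material
5 | (4S)-3-[(2E,6E)-6-methyl-10-(trifluoromethanesulfonyloxy)undeca-2,6,10-trienoyl]-4-phenyl-1,3-oxazolidin-2-one | C=C(OS(=O)(=O)C(F)(F)F)CC/C=C(\C)CC/C=C/C(=O)N1[C@@H](c2ccccc2)COC1=O | intermediate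
6 | (4S)-3-[(3R,6E)-6-methyl-3-(prop-1-en-2-yl)-10-(trifluoromethanesulfonyloxy)undeca-6,10-dienoyl]-4-phenyl-1,3-oxazolidin-2-one | C=C(OS(=O)(=O)C(F)(F)F)CC/C=C(\C)CC[C@H](CC(=O)N1[C@@H](c2ccccc2)COC1=O)C(C)=C | intermediate
7 | (3R,6E)-N-methoxy-N,6-dimethyl-3-(prop-1-en-2-yl)-10-(trifluoromethanesulfonyloxy)undeca-6,10-dienamide | C=C(OS(=O)(=O)C(F)(F)F)CC/C=C(\C)CC[C@H](CC(=O)N(C)OC)C(C)=C | intermediate
8 | 2,3-dihydrofuran | C1=COCC1 | starting material
9 | 5-lithio-2,3-dihydrofuran (not isolated) | [Li]C1=CCCO1 | intermediate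
10 | (4,5-dihydrofuran-2-yl)magnesium bromide (not isolated) | Br[Mg]C1=CCCO1 | intermediate
11 | (5E,9R)-11-(4,5-dihydrofuran-2-yl)-6-methyl-11-oxo-9-(prop-1-en-2-yl)undeca-1,5-dien-2-yl trifluoromethanesulfonate | C=C(OS(=O)(=O)C(F)(F)F)CC/C=C(\C)CC[C@H](CC(=O)C1=CCCO1)C(C)=C | intermediate
12 | (5E,9R,11R)-11-(4,5-dihydrofuran-2-yl)-11-hydroxy-6-methyl-9-(prop-1-en-2-yl)undeca-1,5-dien-2-yl trifluoromethanesulfonate | C=C(OS(=O)(=O)C(F)(F)F)CC/C=C(\C)CC[C@H](C[C@@H](O)C1=CCCO1)C(C)=C | intermediate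
13 | (5E,9R,11R)-11,15-dihydroxy-6-methyl-12-oxo-9-(prop-1-en-2-yl)pentadeca-1,5-dien-2-yl trifluoromethanesulfonate | C=C(OS(=O)(=O)C(F)(F)F)CC/C=C(\C)CC[C@H](C[C@@H](O)C(=O)CCCO)C(C)=C | intermediate
14 | (5E,9R,11R,12S)-11,12,15-trihydroxy-6,12-dimethyl-9-(prop-1-en-2-yl)pentadeca-1,5-dien-2-yl trifluoromethanesulfonate | C=C(OS(=O)(=O)C(F)(F)F)CC/C=C(\C)CC[C@H](C[C@@H](O)[C@@](C)(O)CCCO)C(C)=C | intermediate
15 | (5E,9R,11R,12S)-12-hydroxy-6,12-dimethyl-9-(prop-1-en-2-yl)-2-(trifluoromethanesulfonyloxy)pentadeca-1,5-diene-11,15-diyl diacetate | C=C(OS(=O)(=O)C(F)(F)F)CC/C=C(\C)CC[C@H](C[C@@H](OC(C)=O)[C@@](C)(O)CCCOC(C)=O)C(C)=C | intermediate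
16 | (2S,3R,5R)-2-(3-acetoxypropyl)-2,6-dimethyl-5-[(3E)-3-methyl-7-(trifluoromethanesulfonyloxy)octa-3,7-dien-1-yl]-6-[(trifluoroacetoxymercurio)methyl]oxan-3-yl acetate, both C6 epimers (not isolated) | C=C(OS(=O)(=O)C(F)(F)F)CC/C=C(\C)CC[C@@H]1C[C@@H](OC(C)=O)[C@](C)(CCCOC(C)=O)OC1(C)C[Hg]OC(=O)C(F)(F)F | intermediate
17 | (2S,3R,5R)-2-(3-acetoxypropyl)-2,6,6-trimethyl-5-[(3E)-3-methyl-7-(trifluoromethanesulfonyloxy)octa-3,7-dien-1-yl]oxan-3-yl acetate | C=C(OS(=O)(=O)C(F)(F)F)CC/C=C(\C)CC[C@@H]1C[C@@H](OC(C)=O)[C@](C)(CCCOC(C)=O)OC1(C)C | intermediate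
18 | (2S,3R,5R)-2-(3-hydroxypropyl)-2,6,6-trimethyl-5-[(3E)-3-methyl-7-(trifluoromethanesulfonyloxy)octa-3,7-dien-1-yl]oxan-3-yl acetate | C=C(OS(=O)(=O)C(F)(F)F)CC/C=C(\C)CC[C@@H]1C[C@@H](OC(C)=O)[C@](C)(CCCO)OC1(C)C | intermediate
19 | (2S,3R,5R)-2,6,6-trimethyl-2-(3-oxopropyl)-5-[(3E)-3-methyl-7-(trifluoromethanesulfonyloxy)octa-3,7-dien-1-yl]oxan-3-yl acetate | C=C(OS(=O)(=O)C(F)(F)F)CC/C=C(\C)CC[C@@H]1C[C@@H](OC(C)=O)[C@](C)(CCC=O)OC1(C)C | intermediate
20 | (1R,3R,4S,7R,11E)-7-hydroxy-4,15-epoxycembra-8(19),11-dien-3-yl acetate (CNP0202897.1) | C=C1CC/C=C(\C)CC[C@@H]2C[C@@H](OC(C)=O)[C@](C)(CC[C@H]1O)OC2(C)C | target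

## Step count and risks

Total steps: 13. Longest linear sequence: 13 steps (1 → 20); 4 and 8 are purchased.

The three steps most likely to fail:

Step 5 (key C3–C4 bond). The metallated enol ether may attack the enol triflate or add twice, and the α-alkoxy enone 11 is acid-labile. The fallback sets out from 7 (with 8) and comes back at 13, replacing the oxygen-stabilised sp2 acyl anion by a sulfur-stabilised sp3 one. 8 is opened with propane-1,3-dithiol and BF3·OEt2 to 3-(1,3-dithian-2-yl)propan-1-ol F1. Its dianion (n-BuLi, then MgBr2·OEt2) is acylated by 7 to the keto dithiane (5E,9R)-11-[2-(3-hydroxypropyl)-1,3-dithian-2-yl]-6-methyl-11-oxo-9-(prop-1-en-2-yl)undeca-1,5-dien-2-yl trifluoromethanesulfonate F2. CBS reduction as in step 6 gives the (11R)-carbinol F3, and MeI/CaCO3 in wet MeCN unmasks the ketone to give 13.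

Step 10 (oxane closure). The mercurinium ion could be intercepted by the C11=C12 alkene, or the crowded ditertiary ether may close slowly. The fallback sets out from 15 and comes back at 17, replacing electrophilic mercuration by a radical–polar crossover hydroalkoxylation. The reagents are N,N′-bis(3,5-di-tert-butylsalicylidene)-1,2-cyclohexanediaminocobalt (divalent cobalt, catalytic), N-fluoro-2,4,6-trimethylpyridinium tetrafluoroborate and 1,1,3,3-tetramethyldisiloxane in CH2Cl2. Hydrogen-atom transfer to the isopropenyl group gives the tertiary C15 radical, which is oxidised to the cation and captured by C4–OH to give 17 directly (no new compound, F0).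

Step 13 (macrocyclisation and C7). Oligomerisation and imperfect ligand control at C7 in a macrocyclic transition state are the risks. The fallback sets out from 19 and comes back at 20, setting C7 by reagent-controlled reduction instead of in the bond-forming event. The ring is closed without the chiral ligand (CrCl2, NiCl2 cat., DMF/THF, 2 mM) to the C7-epimeric macrocyclic alcohols F4. Dess–Martin oxidation gives the cross-conjugated enone (1R,3R,4S,11E)-7-oxo-4,15-epoxycembra-8(19),11-dien-3-yl acetate F5. Reduction with (S)-2-methyl-CBS-oxazaborolidine and catecholborane at −78 °C then gives 20 with 7R.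

Further compounds
F1 | step 5 | 3-(1,3-dithian-2-yl)propan-1-ol | OCCCC1SCCCS1
F2 | step 5 | (5E,9R)-11-[2-(3-hydroxypropyl)-1,3-dithian-2-yl]-6-methyl-11-oxo-9-(prop-1-en-2-yl)undeca-1,5-dien-2-yl trifluoromethanesulfonate | C=C(OS(=O)(=O)C(F)(F)F)CC/C=C(\C)CC[C@H](CC(=O)C1(CCCO)SCCCS1)C(C)=C
F3 | step 5 | (5E,9R,11R)-11-hydroxy-11-[2-(3-hydroxypropyl)-1,3-dithian-2-yl]-6-methyl-9-(prop-1-en-2-yl)undeca-1,5-dien-2-yl trifluoromethanesulfonate | C=C(OS(=O)(=O)C(F)(F)F)CC/C=C(\C)CC[C@H](C[C@@H](O)C1(CCCO)SCCCS1)C(C)=C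
F0 | step 10 | none | none
F4 | step 13 | (1R,3R,4S,7RS,11E)-7-hydroxy-4,15-epoxycembra-8(19),11-dien-3-yl acetate (C7 epimer mixture) | C=C1CC/C=C(\C)CC[C@@H]2C[C@@H](OC(C)=O)[C@](C)(CCC1O)OC2(C)C
F5 | step 13 | (1R,3R,4S,11E)-7-oxo-4,15-epoxycembra-8(19),11-dien-3-yl acetate | C=C1CC/C=C(\C)CC[C@@H]2C[C@@H](OC(C)=O)[C@](C)(CCC1=O)OC2(C)C
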